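## Retrosynthetic overview

1. The diaryl enone of the target is traced back to its 4,5-dihydro compound; the C4=C5 bond comes from oxidising the pyrogallol ring and letting the quinone tautomerise (o-quinone → quinone methide → aryl enone).
2. The cis-bicyclo[3.3.0]octenedione is traced back by a retro-α-ketol (1,2-acyl) shift to a 1-hydroxybicyclo[3.2.1]oct-3-ene-2,8-dione.
3. That bridged dione is opened by a retro-(5+2) cycloaddition into the 3-hydroxy-o-quinone of one pentahydroxystilbene (five ring carbons) and the C=C of a second molecule of the same stilbene.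
4. Ring order in the forward sense: bicyclo[3.2.1] system first, then both five-membered rings in the acyl shift, all in one flask under one chiral Lewis acid that fixes C3a/C6a.
5. The pentahydroxystilbene comes from its pentamethyl ether, made by Horner–Wadsworth–Emmons olefination of two commercial aromatics.

Assumption 1: the target is taken to arise in nature from two molecules of 3,3',4,5,5'-pentahydroxy-trans-stilbene by oxidation of one to its 3-hydroxy-o-quinone, (5+2) cycloaddition to the C=C of the other, α-ketol shift and dehydrogenation.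

Assumption 2: the sense of induction of the Sc(III)–pybox catalyst cannot be predicted with confidence; Ph-pybox is used as the enantiomer that delivers the drawn series (checked by ECD and optical rotation against the natural product).

Equivalents in step 3 refer to compound 4.

## Route

Step 1
Reactants: 1 diethyl (3,5-dimethoxybenzyl)phosphonate; 2 3,4,5-trimethoxybenzaldehyde
Product: 3 1,2,3-trimethoxy-5-[(E)-2-(3,5-dimethoxyphenyl)ethenyl]benzene
Conditions: KOtBu (1.2 equiv), THF, 0 °C → rt
Reagents that add atoms: none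
Why: Horner–Wadsworth–Emmons olefination of a benzylic phosphonate with an aromatic aldehyde gives the (E)-stilbene with high selectivity; no stereocentre is formed.

Step 2
Reactants: 3 1,2,3-trimethoxy-5-[(E)-2-(3,5-dimethoxyphenyl)ethenyl]benzene
Product: 4 5-[(E)-2-(3,5-dihydroxyphenyl)ethenyl]benzene-1,2,3-triol
Conditions: BBr3 (8 equiv), CH2Cl2, −78 °C → rt; ice/H2O quench; handled under Ar
Reagents that add atoms: none
Why: Lewis-acid cleavage of aryl methyl ethers (BBr3 demethylation) leaves the (E)-alkene untouched and frees all five phenols; no stereocentre is formed.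

Step 3
Reactants: 4 5-[(E)-2-(3,5-dihydroxyphenyl)ethenyl]benzene-1,2,3-triol (two molecules: one becomes the five-carbon partner, one the two-carbon partner)
Product: 8 (3aS,6aS)-4-(3,5-dihydroxyphenyl)-3-[(E)-2-(3,5-dihydroxyphenyl)ethenyl]-6a-hydroxy-5-(3,4,5-trihydroxyphenyl)-3a,6a-dihydropentalene-1,6-dione, via hydroxy-o-quinone 5 (not isolated), via bicyclo[3.2.1]octenedione adduct 6 (not isolated), via tetrahydropentalenedione 7 (not isolated)
Conditions: Sc(OTf)3 (10 mol%), Ph-pybox (12 mol%, the enantiomer that gives the (3aS,6aS) product), 4 Å MS, THF/CH2Cl2, −40 °C, o-chloranil (0.5 equiv, slow addition); then 0 °C; then o-chloranil (0.5 equiv), 0 °C; aq. Na2S2O4 work-up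
Reagents that add atoms: none
Why: Proposed new method: o-chloranil turns half of 4 into the 3-hydroxy-o-quinone 5, which chelates the chiral Sc(III)–pybox complex through its vicinal C=O/C–O oxygens and so becomes a 2-oxy-pentadienyl cation (perezone/purpurogallin type) that takes up the electron-rich C=C of unoxidised 4 in a (5+2) cycloaddition, the alkene carbon bearing the resorcinol ring (nucleophilic, β to the 4-OH ring) bonding to the ring CH terminus and the quinone-methide-stabilised carbon to the C–O terminus, with the ligand blocking one π-face so that the bridgeheads of 6 are set as (1R,5R); the same chelate (bridgehead O–C1–C8=O held syn-coplanar) then drives a suprafacial 1,2-acyl shift (α-ketol rearrangement) that relieves the strained one-carbon keto bridge, forms both five-membered rings of 7 and carries C5 of 6 unchanged into C3a while C6a follows from the cis fusion; the second half-equivalent of o-chloranil oxidises the pyrogallol ring of 7 to its hydroxy-o-quinone, which tautomerises via the quinone methide to the aryl enone 8 and erases C4/C5, so endo and exo adducts converge on one enantiomer; the closest known reactions are the acid-promoted (5+2) cycloadditions of quinone-derived cations with (E)-arylpropenes including their chiral Ti(IV)-diolate-controlled variants, the chelating-Lewis-acid-catalysed acyl-migrating α-ketol rearrangement of 2-hydroxy-1,3-diketones, and the o-quinone → quinone methide tautomerisation of 4-alkylcatechol quinones.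

## Compound list

1 | diethyl (3,5-dimethoxybenzyl)phosphonate | CCOP(=O)(Cc1cc(OC)cc(OC)c1)OCC | starting material
2 | 3,4,5-trimethoxybenzaldehyde | COc1cc(C=O)cc(OC)c1OC | starting material
3 | 1,2,3-trimethoxy-5-[(E)-2-(3,5-dimethoxyphenyl)ethenyl]benzene | COc1cc(/C=C/c2cc(OC)c(OC)c(OC)c2)cc(OC)c1 | intermediate
4 | 5-[(E)-2-(3,5-dihydroxyphenyl)ethenyl]benzene-1,2,3-triol | Oc1cc(/C=C/c2cc(O)c(O)c(O)c2)cc(O)c1 | intermediate
5 | 5-[(E)-2-(3,5-dihydroxyphenyl)ethenyl]-3-hydroxycyclohexa-3,5-diene-1,2-dione | O=C1C(=O)C(O)=CC(/C=C/c2cc(O)cc(O)c2)=C1 | intermediate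
6 | (1R,5R,6R,7S)-6-(3,5-dihydroxyphenyl)-4-[(E)-2-(3,5-dihydroxyphenyl)ethenyl]-1-hydroxy-7-(3,4,5-trihydroxyphenyl)bicyclo[3.2.1]oct-3-ene-2,8-dione (7-aryl endo under the enone bridge, 6-aryl exo, the two aryls trans) | O=C1C=C(/C=C/c2cc(O)cc(O)c2)[C@H]3[C@H](c2cc(O)cc(O)c2)[C@@H](c2cc(O)c(O)c(O)c2)[C@]1(O)C3=O | intermediate
7 | (3aR,4S,5S,6aS)-4-(3,5-dihydroxyphenyl)-3-[(E)-2-(3,5-dihydroxyphenyl)ethenyl]-6a-hydroxy-5-(3,4,5-trihydroxyphenyl)-3a,4,5,6a-tetrahydropentalene-1,6-dione (H-3a, 6a-OH and 4-aryl on one face, 5-aryl on the other) | O=C1C=C(/C=C/c2cc(O)cc(O)c2)[C@H]2[C@H](c3cc(O)cc(O)c3)[C@@H](c3cc(O)c(O)c(O)c3)C(=O)[C@@]12O | intermediate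
8 | (3aS,6aS)-4-(3,5-dihydroxyphenyl)-3-[(E)-2-(3,5-dihydroxyphenyl)ethenyl]-6a-hydroxy-5-(3,4,5-trihydroxyphenyl)-3a,6a-dihydropentalene-1,6-dione (cis-fused; H-3a and 6a-OH on the same face) | O=C1C=C(/C=C/c2cc(O)cc(O)c2)[C@H]2C(c3cc(O)cc(O)c3)=C(c3cc(O)c(O)c(O)c3)C(=O)[C@@]12O | target

Total step count: 3. Longest linear sequence: 3.

## Steps most likely to fail, with fallbacks

**Step 3 (highest risk).** The quinone 5 can instead self-condense in the purpurogallin manner, add the alkene through oxygen (benzodioxane) or through its own styryl terminus, or leak from 6 by ionisation to an aromatic dihydrobenzofuran. The enantioselectivity in a medium with ten free phenols is untested.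
The fallback sets out from 4, uses 3 kept from step 1 as partner, and returns at 8. Compound 4 is oxidised completely to 5 (o-chloranil, 1.0 equiv, −40 °C) in the presence of 3 equiv of the non-phenolic stilbene 3 and the same Sc(III)–pybox catalyst in CH2Cl2/THF. The only two-carbon partner is then an excess, non-oxidisable arylalkene, which removes redox scrambling and pyrogallol self-condensation. The (5+2) adduct (1R,5R,6R,7S)-4-[(E)-2-(3,5-dihydroxyphenyl)ethenyl]-6-(3,5-dimethoxyphenyl)-1-hydroxy-7-(3,4,5-trimethoxyphenyl)bicyclo[3.2.1]oct-3-ene-2,8-dione F1 shifts in the flask to (3aR,4S,5S,6aS)-3-[(E)-2-(3,5-dihydroxyphenyl)ethenyl]-4-(3,5-dimethoxyphenyl)-6a-hydroxy-5-(3,4,5-trimethoxyphenyl)-3a,4,5,6a-tetrahydropentalene-1,6-dione F2, which is isolated. Dehydrogenation becomes a separate step with DDQ (dioxane, rt) and gives (3aS,6aS)-3-[(E)-2-(3,5-dihydroxyphenyl)ethenyl]-4-(3,5-dimethoxyphenyl)-6a-hydroxy-5-(3,4,5-trimethoxyphenyl)-3a,6a-dihydropentalene-1,6-dione F3. BBr3 (CH2Cl2, −78 → 0 °C) then removes the five methyl groups and gives 8.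

**Step 2.** Risks are incomplete cleavage, HBr-induced cationic oligomerisation of the electron-rich stilbene on quench, and air oxidation of 4 during isolation.
The fallback sets out from 2 and returns at 4; the phenols are freed before the alkene exists. Compound 2 is demethylated (BBr3, CH2Cl2) to 3,4,5-trihydroxybenzaldehyde F4. F4 is condensed with commercial 3,5-dihydroxyphenylacetic acid (piperidine, N-methylimidazole, PEG-200, 150 °C, Ar) in a Knoevenagel/Perkin-type reaction to (E)-2-(3,5-dihydroxyphenyl)-3-(3,4,5-trihydroxyphenyl)prop-2-enoic acid F5 (not isolated). Its 4-hydroxyl-assisted decarboxylation through a quinone methide gives the (E)-stilbene 4 directly.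

**Step 1 (lowest risk).** Possible problems are incomplete conversion or E/Z mixtures.
The fallback sets out from 2 and returns at 3; the stilbene bond is made by arylation instead of olefination. Wittig methylenation of 2 (Ph3PCH3Br, KOtBu, THF, 0 °C) gives 5-ethenyl-1,2,3-trimethoxybenzene F6. Mizoroki–Heck coupling of F6 with 1-bromo-3,5-dimethoxybenzene (Pd(OAc)2, P(o-tol)3, Et3N, DMF, 100 °C) gives 3 with E-selectivity.

## Further compounds

F1 | step 3 | (1R,5R,6R,7S)-4-[(E)-2-(3,5-dihydroxyphenyl)ethenyl]-6-(3,5-dimethoxyphenyl)-1-hydroxy-7-(3,4,5-trimethoxyphenyl)bicyclo[3.2.1]oct-3-ene-2,8-dione | O=C1C=C(/C=C/c2cc(O)cc(O)c2)[C@H]3[C@H](c2cc(OC)cc(OC)c2)[C@@H](c2cc(OC)c(OC)c(OC)c2)[C@]1(O)C3=O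
F2 | step 3 | (3aR,4S,5S,6aS)-3-[(E)-2-(3,5-dihydroxyphenyl)ethenyl]-4-(3,5-dimethoxyphenyl)-6a-hydroxy-5-(3,4,5-trimethoxyphenyl)-3a,4,5,6a-tetrahydropentalene-1,6-dione | O=C1C=C(/C=C/c2cc(O)cc(O)c2)[C@H]2[C@H](c3cc(OC)cc(OC)c3)[C@@H](c3cc(OC)c(OC)c(OC)c3)C(=O)[C@@]12O
F3 | step 3 | (3aS,6aS)-3-[(E)-2-(3,5-dihydroxyphenyl)ethenyl]-4-(3,5-dimethoxyphenyl)-6a-hydroxy-5-(3,4,5-trimethoxyphenyl)-3a,6a-dihydropentalene-1,6-dione | O=C1C=C(/C=C/c2cc(O)cc(O)c2)[C@H]2C(c3cc(OC)cc(OC)c3)=C(c3cc(OC)c(OC)c(OC)c3)C(=O)[C@@]12O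
F4 | step 2 | 3,4,5-trihydroxybenzaldehyde | O=Cc1cc(O)c(O)c(O)c1
F5 | step 2 | (E)-2-(3,5-dihydroxyphenyl)-3-(3,4,5-trihydroxyphenyl)prop-2-enoic acid | OC(=O)/C(c1cc(O)cc(O)c1)=C/c1cc(O)c(O)c(O)c1
F6 | step 1 | 5-ethenyl-1,2,3-trimethoxybenzene | C=Cc1cc(OC)c(OC)c(OC)c1
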